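## The problem

1. The target is a germacranolide. Germacrane numbers are used for it and for every intermediate: C1 (epoxide CH), C2 (CHOH), C3, C4 (CH bearing the aldehyde C15), C5, C6 (lactone oxygen), C7, C8 (ester oxygen), C9, C10 (epoxide carbon bearing the methyl C14), C11–C13 (methylene lactone). α is the face of H-7 in the flat drawing.
2. The SMILES string reads as 1R,2S,4S,6R,7S,8S,10R. That means 2α-OH, 4β-CHO, a trans-fused lactone (6α-O, 7β-C11), an 8α-ester of (E)-2-methylbut-2-enoic (tiglic) acid, and a 1β,10α-epoxide with C2 and C9 trans, so the epoxide descends from a 1(10)E alkene.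
3. The hardest feature is the ten-membered carbocycle. Closing it end to end costs both entropy and transannular strain, and an E-trisubstituted alkene must be accommodated in it.
4. The seven stereocentres form two contiguous triads (C1/C2/C10 and C6/C7/C8) plus the lone C4. Inside each triad the carbinol can steer its neighbours. The triads and C4 are remote from each other on a floppy ring and cannot control one another there.
5. A pseudo-mirror plane runs through C4 and C9 (C2/C6, C1/C7, C10/C8). Each half is an allylic alcohol whose alkene has been functionalised from the periphery: by an oxygen atom on one side, by carbon and oxygen on the other.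
6. The feature that makes the key step possible is the chain C7–C8–C9, which links the oxygen-bearing C6 to the C1–C10 unit. A 6-ketone with a 1(10)E alkene is therefore a δ,ε-unsaturated ketone. A bond drawn across the ring from C1 to C6 turns C1–C2–C3–C4–C5–C6 into a cyclohexane that holds C2 and C4. It leaves C7=C8 and C9=C10(C14) as alkenyl arms on C6 and C1, which is the oxy-Cope retron. The oxygen site C8 lies β to that ketone and can first carry a leaving group.
7. Several groups will not survive rough treatment.
   - The aldehyde is epimerisable at C4, and its C4 epimer could lock as a five-membered lactol with the 2-OH.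
   - The methylene lactone is a Michael acceptor.
   - The epoxy alcohol is prone to Payne migration and acid opening.
   - A free 8-OH next to the lactone can undergo an acyl shift.

   These groups must appear last and under non-basic conditions.

## Retrosynthesis

**33 ⇒ 32 ⇒ 31.** No C–C bond is cut. The aldehyde returns to the primary alcohol 32, and the C1–O–C10 bridge is removed to give the 1(10)E alkene diol 31.
- This order keeps the epimerisable aldehyde and the acid-labile epoxide out of all earlier steps.
- The forward reactions must oxidise a primary alcohol beside a secondary one.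
- They must also deliver oxygen to the outer face of the only electron-rich alkene, on the side of the 2α-OH.

**31 ⇒ 30 ⇒ 28 + 29.** The two O–Si bonds and the O8–acyl bond are cut. The ester goes on after the lactone chemistry because a tiglate would not survive carbanion conditions. Acid chloride 29 is purchasable. The forward step is a plain acylation of the only free hydroxyl.

**28 ⇒ 27 ⇒ 26.** C11=C13 and C7–C11 are cut, which leaves a 7α,8α-epoxide and a phosphonoacetate on O6.
- The neighbouring cut, alkylation of a C7 enolate of a 6-ketone, is ruled out. Any enolate at C7 has the C8 oxygen in the β position and would expel it.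
- In 26 the carbanion sits at C11, and the tether fixes the site of attack (C7, five-membered ring).
- SN2 inversion writes 7β-C11 and leaves 8α-O. The same phosphonate then delivers C13.
- Three bonds and two stereocentres arise from one ester.

**26 ⇒ 24 + 25 ⇒ 23 ⇒ 22.** The C6–O bond (formed with inversion), the epoxide oxygen and the C6–H bond are removed.
- A Z-allylic alcohol in a medium ring is epoxidised from the exposed face, on the side of its hydroxyl, when H-6 eclipses the alkene.
- This gives the epoxide trans to the hydroxyl in the flat drawing. The 6β-alcohol 23 therefore leads to the 7α,8α-epoxide 24, and the Mitsunobu esterification with 25 corrects C6 at no cost in steps.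
- Dienone 22 carries only the stereocentres C2 and C4.

**22 ⇒ 21 ⇒ 19 (key disconnection).** C8–C9 is cut, C1–C6 is restored, and a phenoxy group is put back on C8.
- The ten-membered ring is never closed from its ends. It is unveiled from the cyclohexanol 19 by an anionic oxy-Cope rearrangement, followed by loss of phenoxide from enolate 21.
- The same bond set could be approached by a Grob fragmentation, but that would need a tertiary leaving group at C10.
- The rearrangement needs only two alkenyl arms that are trans on a chair.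
- The forward step must give 1(10)E and 7Z and must leave the skipped diene unconjugated.

**19 ⇒ 13 + 16; 16 ⇒ 14.** The C6–C7 bond is cut to ketone 13 and the two-carbon bromide 16, which is made in one operation from phenyl vinyl ether 14. The addition must occur trans to the isopropenyl group and without enolisation of 13.

**13 ⇒ 12 ⇒ 10 ⇒ 8 + 9 ⇒ 7.** O–Si, C2–O and C1–C10 are cut. On a 5-substituted cyclohexenone, C4 controls C2 through the 3,5-trans rule. This is the only place in the route where the remote pair C2/C4 can be related reliably. C1 is a throw-away centre.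

**7 ⇒ 3 + 4; 3 ⇒ 2 ⇒ 1.** The ring C1–C6 is cut at C4–C5 and C1=C2 into an enal and acetoacetate 4. A single catalytic asymmetric Michael addition sets C4, the source of all absolute configuration that is not reagent-controlled.

## Roads not taken

**Alternative 1:** (the most obvious) cut C6–C7 and O6–C12.
- Forward key step: intramolecular Nozaki–Hiyama allylation of the ω-formyl 2-(bromomethyl)enoate A1 with CrCl2 (divalent chromium), followed by lactonisation to A2.
- It forms the lactone and C6/C7 at once. However, it closes the strained E-cyclodecene end to end at high dilution.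
- It needs a linear precursor in which C2, C4 and C8 are each set by a separate asymmetric operation.
- C6/C7 are related to C8 only through an acyclic model inside a macrocyclic transition state.
- The chosen plan relates C2 to C4 on a chair and never has to pay for ring closure.

**Alternative 2:** cut C7=C8 of alcohol 23.
- Forward key step: ring-closing metathesis of triene A3 with the second-generation Grubbs catalyst.
- The Z alkene would be the natural outcome. However, ten-membered carbocycles are the least favourable size for metathesis, so oligomers and ring-opened equilibria compete.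
- The 1,4-diene unit invites alkene migration by ruthenium hydrides.
- A3 again needs three independently made stereocentres and a preformed E-trisubstituted alkene.
- The rearrangement of 19 gives both alkene geometries from one transition state.

**Alternative 3:** cut C6–C7 within a larger ring.
- Forward key step: transannular [2,3]-Wittig ring contraction of the thirteen-membered bis-allylic ether A4 to the dienol A5.
- The contraction is attractive, but the carbanion at C6 must be allylic, which forces a C4=C5 alkene into the ring.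
- C4 and the aldehyde would then have to come from a chemoselective saturation of one of three alkenes, with C4 set by protonation.
- The isopropenyl group of A5 would still need two oxidations to become the lactone.
- The chosen plan carries C4 from the first asymmetric step.

Key step: step 10

## Steps

Step 1
Reactants: 1 (Z)-but-2-ene-1,4-diol
Product: 2 (Z)-4-(tert-butyldiphenylsilyloxy)but-2-en-1-ol
Conditions: t-BuPh2SiCl (0.3 equiv), imidazole, THF, 0 °C
Reagents that add atoms: tert-butyl(chloro)diphenylsilane, CC(C)(C)[Si](Cl)(c1ccccc1)c1ccccc1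
Why: Statistical monosilylation of a cheap symmetric diol used in excess; the acid-stable silyl group is needed for step 3.

Step 2
Reactants: 2 (Z)-4-(tert-butyldiphenylsilyloxy)but-2-en-1-ol
Product: 3 (E)-4-(tert-butyldiphenylsilyloxy)but-2-enal
Conditions: [C5H5NH][CrO3Cl], CH2Cl2, rt
Reagents that add atoms: none
Why: Chlorochromate oxidation of an allylic alcohol; the Z enal should isomerise to the conjugated E enal under the mildly acidic conditions, and the geometry is levelled in any case in the iminium ion of step 3.

Step 3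
Reactants: 3 (E)-4-(tert-butyldiphenylsilyloxy)but-2-enal; 4 tert-butyl acetoacetate
Product: 7 (S)-5-[(tert-butyldiphenylsilyloxy)methyl]cyclohex-2-en-1-one, via Michael adduct 5 (not isolated), via keto ester 6 (not isolated)
Conditions: (R)-α,α-diphenylprolinol trimethylsilyl ether (10 mol %), PhCO2H (10 mol %), toluene, rt; then p-TsOH·H2O (20 mol %), toluene, 80 °C
Reagents that add atoms: none
Why: Iminium-catalysed Michael addition of the β-keto ester, then acid-promoted aldol condensation, tert-butyl ester cleavage and decarboxylation (organocatalytic cyclohexenone annulation). The diphenyl(silyloxy)methyl group of the R catalyst shields one face of the E iminium ion, so that C5 adds to the open face of C4 and sets the 4β-CH2O substituent.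

Step 4
Reactants: 7 (S)-5-[(tert-butyldiphenylsilyloxy)methyl]cyclohex-2-en-1-one
Product: 8 (S)-5-[(tert-butyldiphenylsilyloxy)methyl]-2-iodocyclohex-2-en-1-one
Conditions: I2, pyridine, CH2Cl2, 0 °C to rt
Reagents that add atoms: iodine, II
Why: α-Iodination of an enone by conjugate addition of pyridine, iodination of the enolate and elimination; C4 is not touched.

Step 5
Reactants: 8 (S)-5-[(tert-butyldiphenylsilyloxy)methyl]-2-iodocyclohex-2-en-1-one; 9 isopropenylboronic acid pinacol ester
Product: 10 (S)-5-[(tert-butyldiphenylsilyloxy)methyl]-2-(prop-1-en-2-yl)cyclohex-2-en-1-one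
Conditions: PdCl2(dppf) (3 mol %), K3PO4, THF/H2O, 40 °C
Reagents that add atoms: none
Why: Suzuki–Miyaura coupling of a 2-iodoenone forms C1–C10 and brings in C9, C10 and C14; the cross-conjugated dienone is used promptly to avoid Diels–Alder dimerisation.

Step 6
Reactants: 10 (S)-5-[(tert-butyldiphenylsilyloxy)methyl]-2-(prop-1-en-2-yl)cyclohex-2-en-1-one
Product: 12 (2S,3S,5S)-5-[(tert-butyldiphenylsilyloxy)methyl]-3-hydroxy-2-(prop-1-en-2-yl)cyclohexan-1-one, via boryl ketone 11 (not isolated)
Conditions: B2pin2, CuCl (5 mol %), Xantphos (5 mol %), NaOt-Bu (10 mol %), MeOH (2 equiv), THF, 0 °C; then NaBO3·4H2O, THF/H2O, rt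
Reagents that add atoms: sodium perborate, [Na+].[Na+].O[B-]1(O)OO[B-](O)(O)OO1
Why: Copper-catalysed conjugate borylation and oxidation with retention (formal hydration of the enone). The boryl-copper species adds axially to C2 anti to the equatorial C4 substituent (3,5-trans rule), which sets 2α-O relative to 4β-C15; kinetic α-protonation places the isopropenyl group equatorial at the disposable centre C1.

Step 7
Reactants: 12 (2S,3S,5S)-5-[(tert-butyldiphenylsilyloxy)methyl]-3-hydroxy-2-(prop-1-en-2-yl)cyclohexan-1-one
Product: 13 (2S,3S,5S)-5-[(tert-butyldiphenylsilyloxy)methyl]-2-(prop-1-en-2-yl)-3-(triisopropylsilyloxy)cyclohexan-1-one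
Conditions: i-Pr3SiOTf, 2,6-lutidine, CH2Cl2, −78 to −20 °C
Reagents that add atoms: triisopropylsilyl triflate, CC(C)[Si](OS(=O)(=O)C(F)(F)F)(C(C)C)C(C)C
Why: Silylation with a hindered, non-nucleophilic base avoids retro-aldol cleavage and β-elimination of the aldol-type ketone; the bulky group is chosen because it should not migrate to O6 in step 10.

Step 8
Reactants: 14 phenyl vinyl ether
Product: 16 (Z)-(2-bromoethenyloxy)benzene, via dibromide 15 (not isolated)
Conditions: Br2, CH2Cl2, −78 °C; then PhNEt2, 90 °C
Reagents that add atoms: bromine, BrBr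
Why: Bromine addition to the enol ether and dehydrobromination, the standard access to (Z)-2-bromovinyl ethers; loss of the α-bromine with a β-hydrogen by anti elimination favours the Z isomer, which is purified by distillation.

Step 9
Reactants: 16 (Z)-(2-bromoethenyloxy)benzene; 13 (2S,3S,5S)-5-[(tert-butyldiphenylsilyloxy)methyl]-2-(prop-1-en-2-yl)-3-(triisopropylsilyloxy)cyclohexan-1-one
Product: 19 (1S,2S,3S,5S)-5-[(tert-butyldiphenylsilyloxy)methyl]-1-[(Z)-2-phenoxyethenyl]-2-(prop-1-en-2-yl)-3-(triisopropylsilyloxy)cyclohexan-1-ol, via vinyllithium 17 (not isolated), via organocerium 18 (not isolated)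
Conditions: 16, t-BuLi (2 equiv), Et2O, −78 °C; CeCl3, THF, −78 °C; then 13, −78 °C; pH 7 buffer
Reagents that add atoms: none
Why: Bromine–lithium exchange with retention (the Z reagent is stabilised by O–Li contact and cannot eliminate anti) and carbonyl addition of the weakly basic organocerium, which suppresses enolisation of 13. The axial 2α-silyloxy group blocks the axial trajectory at C6, so attack is equatorial and the two alkenyl arms become trans-diequatorial; the work-up is neutral because 19 is acid-labile.

Step 10
Reactants: 19 (1S,2S,3S,5S)-5-[(tert-butyldiphenylsilyloxy)methyl]-1-[(Z)-2-phenoxyethenyl]-2-(prop-1-en-2-yl)-3-(triisopropylsilyloxy)cyclohexan-1-ol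
Product: 22 (2Z,5E,7S,9S)-9-[(tert-butyldiphenylsilyloxy)methyl]-5-methyl-7-(triisopropylsilyloxy)cyclodeca-2,5-dien-1-one (C6 ketone; 7Z; 1(10)E), via potassium alkoxide 20 (not isolated), via phenoxy enolate 21 (not isolated)
Conditions: KN(SiMe3)2 (1.05 equiv), 18-crown-6, THF, 0 to 40 °C; pH 7 buffer
Reagents that add atoms: none
Why: Deprotonation gives the tertiary alkoxide 20, whose C1–C6 bond is weakened by the oxyanion, and an anionic oxy-Cope rearrangement forms C8–C9 while C1–C6 breaks; the closest known reaction type is the four-carbon ring expansion of trans-1,2-dialkenylcyclohexanols to (E)-cyclodec-5-enones, followed here by the known β-elimination of an oxygen leaving group from the product enolate. No ring is closed from chain ends: the ten-membered ring arises in a suprafacial six-centre [3,3] shift through a chair transition state that resembles a trans-decalin, because both arms are equatorial on the cyclohexane chair. This chair places C2 and C9 anti across the new C1=C10 bond and so fixes 1(10)E. The Z phenoxy group is axial in the chair, so in enolate 21 the C8–O bond lies close to the enolate plane; the short rotation that brings it into overlap turns C9 towards C6, and E1cB loss of phenoxide should therefore give the 7Z enone, which is also the less strained isomer, so that reversible phenoxide addition can only correct a 7E contaminant. No lasting stereocentre is created (C1 and C6 are erased, C8 is transient) and C2 and C4 are untouched, so either C1 epimer of 13 converges on 22. The selectivities needed are chair over boat, secured by the trans-diequatorial arms, and elimination without further enolisation, secured by one equivalent of base and by a leaving group (phenoxide) too weakly basic to deprotonate the doubly allylic C9. The triisopropylsilyl group is expected to resist migration from O2 to the 1,3-diaxial O6 in 20.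

Step 11
Reactants: 22 (2Z,5E,7S,9S)-9-[(tert-butyldiphenylsilyloxy)methyl]-5-methyl-7-(triisopropylsilyloxy)cyclodeca-2,5-dien-1-one
Product: 23 6β-allylic alcohol (6S; 7Z; 1(10)E; 2α-OTIPS; 4β-CH2OTBDPS)
Conditions: (R)-2-methyl-CBS-oxazaborolidine (0.2 equiv), catecholborane, toluene, −78 °C
Reagents that add atoms: none
Why: Corey–Bakshi–Shibata 1,2-reduction of an enone; the alkenyl flank (C7) acts as the large group, so the R catalyst should give the 6S (6β) alcohol under reagent control. Catecholborane at low temperature spares the strained alkene.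

Step 12
Reactants: 23 6β-allylic alcohol (6S; 7Z; 1(10)E; 2α-OTIPS; 4β-CH2OTBDPS)
Product: 24 7α,8α-epoxy-6β-alcohol (cis-epoxide; 1(10)E; 2α-OTIPS; 4β-CH2OTBDPS)
Conditions: Ti(Oi-Pr)4 (0.2 equiv), t-BuOOH (decane), 4 Å molecular sieves, CH2Cl2, −20 °C
Reagents that add atoms: tert-butyl hydroperoxide, CC(C)(C)OO
Why: Titanium-catalysed hydroxyl-directed epoxidation touches only the alkene of the free allylic alcohol, not C1=C10. With H-6 eclipsing the Z alkene (minimal A(1,3) strain), C5 lies over the concave face and O6 over the exposed face, so oxygen arrives on the exposed face beside O6, which corresponds to the epoxide trans to the hydroxyl in the flat drawing, that is 7α,8α.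

Step 13
Reactants: 24 7α,8α-epoxy-6β-alcohol (cis-epoxide; 1(10)E; 2α-OTIPS; 4β-CH2OTBDPS); 25 diethylphosphonoacetic acid
Product: 26 6α-(diethoxyphosphorylacetoxy)-7α,8α-epoxide (1(10)E; 2α-OTIPS; 4β-CH2OTBDPS)
Conditions: PPh3, DIAD, toluene, 0 °C to rt
Reagents that add atoms: none
Why: Mitsunobu esterification of an epoxy alcohol with a sufficiently acidic carboxylic acid; SN2 inversion at C6 installs the final 6α-oxygen (6R) and the C11–C12 unit in one step under neutral conditions.

Step 14
Reactants: 26 6α-(diethoxyphosphorylacetoxy)-7α,8α-epoxide (1(10)E; 2α-OTIPS; 4β-CH2OTBDPS)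
Product: 28 8α-hydroxy α-methylene-γ-lactone (6α,12-olide; 7β-C11; 1(10)E; 2α-OTIPS; 4β-CH2OTBDPS), via phosphono lactone 27 (not isolated)
Conditions: NaH (1.05 equiv), THF, 0 to 45 °C; then (CH2O)n, rt
Reagents that add atoms: formaldehyde (from paraformaldehyde), C=O
Why: Intramolecular 5-exo opening of the epoxide by the stabilised phosphonoacetate carbanion, then Horner–Wadsworth–Emmons methylenation. Backside attack at C7 gives 7β-C11 (trans-fused lactone) and keeps 8α-O; the C8 alkoxide is quenched at once by the more acidic C11–H of 27, which generates the olefination carbanion without further base and keeps the alkoxide from attacking the lactone.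

Step 15
Reactants: 28 8α-hydroxy α-methylene-γ-lactone (6α,12-olide; 7β-C11; 1(10)E; 2α-OTIPS; 4β-CH2OTBDPS); 29 tigloyl chloride
Product: 30 8α-tiglate (6α,12-olide; 1(10)E; 2α-OTIPS; 4β-CH2OTBDPS)
Conditions: pyridine, DMAP (cat.), CH2Cl2, 0 °C
Reagents that add atoms: none
Why: Acylation of the only free hydroxyl; the E acid chloride is the thermodynamically stable isomer, so the ester geometry is safe.

Step 16
Reactants: 30 8α-tiglate (6α,12-olide; 1(10)E; 2α-OTIPS; 4β-CH2OTBDPS)
Product: 31 2α,15-diol (8α-tiglate; 6α,12-olide; 1(10)E)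
Conditions: HF·pyridine, pyridine, THF, 0 °C to rt
Reagents that add atoms: none
Why: Buffered fluoride removes both silyl groups in one operation without base, which protects the methylene lactone and both esters; no epoxide is present yet.

Step 17
Reactants: 31 2α,15-diol (8α-tiglate; 6α,12-olide; 1(10)E)
Product: 32 1β,10α-epoxy-2α,15-diol (8α-tiglate; 6α,12-olide)
Conditions: m-CPBA, CH2Cl2, 0 °C
Reagents that add atoms: 3-chloroperoxybenzoic acid, O=C(OO)c1cccc(Cl)c1
Why: Peracid epoxidation of the only electron-rich alkene (tiglate and methylene lactone are deactivated). A(1,3) strain with the cis C14 methyl keeps H-2 in the alkene plane, the ring holds C3 over the inner face and the 2-OH over the outer face, so peripheral attack and hydrogen-bond delivery coincide and should give 1R,10R.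

Step 18
Reactants: 32 1β,10α-epoxy-2α,15-diol (8α-tiglate; 6α,12-olide)
Product: 33 CNP0307768.2 (target)
Conditions: TEMPO (0.1 equiv), PhI(OAc)2, CH2Cl2, rt
Reagents that add atoms: none
Why: Oxoammonium oxidation is selective for the primary alcohol over the hindered secondary epoxy alcohol and is base-free, so C4 should not epimerise; the 4β-aldehyde cannot form a lactol with the 2α-hydroxyl.

## Compound list

1 | (Z)-but-2-ene-1,4-diol | OC/C=C\CO | starting material
2 | (Z)-4-(tert-butyldiphenylsilyloxy)but-2-en-1-ol | OC/C=C\CO[Si](c1ccccc1)(c1ccccc1)C(C)(C)C | intermediate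
3 | (E)-4-(tert-butyldiphenylsilyloxy)but-2-enal | O=C/C=C/CO[Si](c1ccccc1)(c1ccccc1)C(C)(C)C | intermediate
4 | tert-butyl acetoacetate | CC(=O)CC(=O)OC(C)(C)C | starting material
5 | Michael adduct, tert-butyl (3S)-2-acetyl-3-[(tert-butyldiphenylsilyloxy)methyl]-5-oxopentanoate (C5 epimers) | CC(=O)C(C(=O)OC(C)(C)C)[C@H](CC=O)CO[Si](c1ccccc1)(c1ccccc1)C(C)(C)C | intermediate
6 | keto ester, tert-butyl (6S)-6-[(tert-butyldiphenylsilyloxy)methyl]-2-oxocyclohex-3-ene-1-carboxylate (C5 epimers) | O=C1C=CC[C@H](CO[Si](c2ccccc2)(c2ccccc2)C(C)(C)C)C1C(=O)OC(C)(C)C | intermediate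
7 | (S)-5-[(tert-butyldiphenylsilyloxy)methyl]cyclohex-2-en-1-one | O=C1C[C@@H](CO[Si](c2ccccc2)(c2ccccc2)C(C)(C)C)CC=C1 | intermediate
8 | (S)-5-[(tert-butyldiphenylsilyloxy)methyl]-2-iodocyclohex-2-en-1-one | O=C1C[C@@H](CO[Si](c2ccccc2)(c2ccccc2)C(C)(C)C)CC=C1I | intermediate
9 | isopropenylboronic acid pinacol ester | CC(=C)B1OC(C)(C)C(C)(C)O1 | starting material
10 | (S)-5-[(tert-butyldiphenylsilyloxy)methyl]-2-(prop-1-en-2-yl)cyclohex-2-en-1-one | O=C1C[C@@H](CO[Si](c2ccccc2)(c2ccccc2)C(C)(C)C)CC=C1C(C)=C | intermediate
11 | boryl ketone (2α-Bpin, C1 isopropenyl cis to boron, 4β-CH2OTBDPS) | O=C1C[C@@H](CO[Si](c2ccccc2)(c2ccccc2)C(C)(C)C)C[C@H](B2OC(C)(C)C(C)(C)O2)[C@@H]1C(C)=C | intermediate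
12 | (2S,3S,5S)-5-[(tert-butyldiphenylsilyloxy)methyl]-3-hydroxy-2-(prop-1-en-2-yl)cyclohexan-1-one | O=C1C[C@@H](CO[Si](c2ccccc2)(c2ccccc2)C(C)(C)C)C[C@H](O)[C@@H]1C(C)=C | intermediate
13 | (2S,3S,5S)-5-[(tert-butyldiphenylsilyloxy)methyl]-2-(prop-1-en-2-yl)-3-(triisopropylsilyloxy)cyclohexan-1-one | O=C1C[C@@H](CO[Si](c2ccccc2)(c2ccccc2)C(C)(C)C)C[C@H](O[Si](C(C)C)(C(C)C)C(C)C)[C@@H]1C(C)=C | intermediate
14 | phenyl vinyl ether | C=COc1ccccc1 | starting material
15 | (1,2-dibromoethoxy)benzene | BrCC(Br)Oc1ccccc1 | intermediate
16 | (Z)-(2-bromoethenyloxy)benzene | Br/C=C\Oc1ccccc1 | intermediate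
17 | (Z)-2-phenoxyethenyllithium | [Li]/C=C\Oc1ccccc1 | intermediate
18 | (Z)-2-phenoxyethenylcerium dichloride | Cl[Ce](Cl)/C=C\Oc1ccccc1 | intermediate
19 | (1S,2S,3S,5S)-5-[(tert-butyldiphenylsilyloxy)methyl]-1-[(Z)-2-phenoxyethenyl]-2-(prop-1-en-2-yl)-3-(triisopropylsilyloxy)cyclohexan-1-ol | O[C@]1(/C=C\Oc2ccccc2)C[C@@H](CO[Si](c2ccccc2)(c2ccccc2)C(C)(C)C)C[C@H](O[Si](C(C)C)(C(C)C)C(C)C)[C@@H]1C(C)=C | intermediate
20 | potassium alkoxide of 19 | [K+].[O-][C@]1(/C=C\Oc2ccccc2)C[C@@H](CO[Si](c2ccccc2)(c2ccccc2)C(C)(C)C)C[C@H](O[Si](C(C)C)(C(C)C)C(C)C)[C@@H]1C(C)=C | intermediate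
21 | potassium enolate (C6=C7 enolate, 8α-phenoxy, 1(10)E) | [K+].[O-]/C1=C\[C@@H](Oc2ccccc2)C/C(C)=C/[C@@H](O[Si](C(C)C)(C(C)C)C(C)C)C[C@H](CO[Si](c2ccccc2)(c2ccccc2)C(C)(C)C)C1 | intermediate
22 | (2Z,5E,7S,9S)-9-[(tert-butyldiphenylsilyloxy)methyl]-5-methyl-7-(triisopropylsilyloxy)cyclodeca-2,5-dien-1-one | O=C1C[C@@H](CO[Si](c2ccccc2)(c2ccccc2)C(C)(C)C)C[C@H](O[Si](C(C)C)(C(C)C)C(C)C)/C=C(\C)C/C=C\1 | intermediate
23 | 6β-allylic alcohol (6S, 7Z, 1(10)E, 2α-OTIPS, 4β-CH2OTBDPS) | O[C@H]1C[C@@H](CO[Si](c2ccccc2)(c2ccccc2)C(C)(C)C)C[C@H](O[Si](C(C)C)(C(C)C)C(C)C)/C=C(\C)C/C=C\1 | intermediate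
24 | 7α,8α-epoxy-6β-alcohol | O[C@H]1C[C@@H](CO[Si](c2ccccc2)(c2ccccc2)C(C)(C)C)C[C@H](O[Si](C(C)C)(C(C)C)C(C)C)/C=C(\C)C[C@@H]2O[C@@H]21 | intermediate
25 | diethylphosphonoacetic acid | OC(=O)CP(=O)(OCC)OCC | starting material
26 | 6α-(diethoxyphosphorylacetoxy)-7α,8α-epoxide | CCOP(=O)(OCC)CC(=O)O[C@@H]1C[C@@H](CO[Si](c2ccccc2)(c2ccccc2)C(C)(C)C)C[C@H](O[Si](C(C)C)(C(C)C)C(C)C)/C=C(\C)C[C@@H]2O[C@@H]21 | intermediate
27 | 11-(diethoxyphosphoryl)-8α-hydroxy-6α,12-olide (C11 epimers) | CCOP(=O)(OCC)C1C(=O)O[C@@H]2C[C@@H](CO[Si](c3ccccc3)(c3ccccc3)C(C)(C)C)C[C@H](O[Si](C(C)C)(C(C)C)C(C)C)/C=C(\C)C[C@H](O)[C@@H]12 | intermediate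
28 | 8α-hydroxy α-methylene-γ-lactone | C=C1C(=O)O[C@@H]2C[C@@H](CO[Si](c3ccccc3)(c3ccccc3)C(C)(C)C)C[C@H](O[Si](C(C)C)(C(C)C)C(C)C)/C=C(\C)C[C@H](O)[C@@H]12 | intermediate
29 | tigloyl chloride, (E)-2-methylbut-2-enoyl chloride | C/C=C(\C)C(=O)Cl | starting material
30 | 8α-tiglate bis-silyl ether | C=C1C(=O)O[C@@H]2C[C@@H](CO[Si](c3ccccc3)(c3ccccc3)C(C)(C)C)C[C@H](O[Si](C(C)C)(C(C)C)C(C)C)/C=C(\C)C[C@H](OC(=O)/C(C)=C/C)[C@@H]12 | intermediate
31 | 2α,15-diol, 1(10)E alkene | C=C1C(=O)O[C@@H]2C[C@@H](CO)C[C@H](O)/C=C(\C)C[C@H](OC(=O)/C(C)=C/C)[C@@H]12 | intermediate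
32 | 1β,10α-epoxy-2α,15-diol | C=C1C(=O)O[C@@H]2C[C@@H](CO)C[C@H](O)[C@H]3O[C@]3(C)C[C@H](OC(=O)/C(C)=C/C)[C@@H]12 | intermediate
33 | CNP0307768.2 (1R,2S,4S,6R,7S,8S,10R) | C=C1C(=O)O[C@@H]2C[C@@H](C=O)C[C@H](O)[C@H]3O[C@]3(C)C[C@H](OC(=O)/C(C)=C/C)[C@@H]12 | target

## Step count and least certain steps

Total step count: 18. Longest linear sequence: 17 (steps 1–7 and 9–18). Step 8 is a one-step branch.

**Step 10 (key step).**
- What may go wrong:
  - The axial phenoxy group may raise the chair transition state enough for boat or dissociative pathways, which would erode the 1(10)E geometry.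
  - Silyl migration from O2 to O6 may quench the accelerating alkoxide.
  - Prolonged contact with phenoxide may move the skipped diene into conjugation.
- Fallback, from 13 back to 22:
  1. Vinylmagnesium bromide and CeCl3 give the plain vinyl carbinol F1.
  2. KH and 18-crown-6 bring about the unsubstituted oxy-Cope ring expansion.
  3. The regiodefined enolate is trapped with PhSeCl at −78 °C to give the 7-phenylselanyl ketone F2.
  4. Oxidation with H2O2 and pyridine triggers selenoxide syn elimination towards C8.
  5. If this gives the 7E dienone F3, it is equilibrated to the less strained 22 with a catalytic thiol by reversible conjugate addition.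

**Step 6.**
- What may go wrong:
  - Protonation of the intermediate dienolate at C9 instead of C1 would pull the isopropenyl alkene into conjugation.
  - β-Elimination of the new oxygen function may occur during the basic oxidation.
- Fallback, from 10 back to 12:
  1. Weitz–Scheffer epoxidation (H2O2, NaOH, MeOH) attacks C2 anti to the C4 substituent and gives the 1α,2α-epoxy ketone F4.
  2. SmI2 in THF/MeOH at −90 °C cleaves the Cα–O bond reductively, and the samarium enolate is protonated in the cold.

**Step 11.**
- What may go wrong: facial selectivity may be poor, because both flanks of the ketone are ring chains and the conformational bias of the ring may oppose the catalyst.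

**Step 14.**
- What may go wrong:
  - The 5-exo opening by the stabilised and hindered carbanion may be sluggish.
  - Competing processes are 6-endo attack at C8, base-induced isomerisation of the epoxide to an allylic alcohol, and acyl shift from O6 to O8.
- Fallback, from 24 back to 28, separates ring formation from methylenation:
  1. Mitsunobu esterification with mono-allyl malonate gives the epoxy malonate F5.
  2. Its smaller and more nucleophilic carbanion (NaH) closes the allyl ester lactone F6.
  3. Pd(PPh3)4 and morpholine free the lactone acid F7.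
  4. Formaldehyde and diethylamine effect decarboxylative Mannich methylenation.

**Step 17.**
- What may go wrong:
  - Attack may occur through a minor ring conformer on the other alkene face.
  - The acid by-product may open the new trisubstituted epoxide.
- Fallback, from 30 back to 32:
  1. Acid-free epoxidation of the silyl ether 30 with dimethyldioxirane relies on peripheral attack alone and gives the epoxide bis-silyl ether F8.
  2. F8 is desilylated with acetic acid-buffered Bu4NF.

## Further compounds

F1 | step 10 | vinyl carbinol, 1-ethenyl analogue of 19 | O[C@]1(C=C)C[C@@H](CO[Si](c2ccccc2)(c2ccccc2)C(C)(C)C)C[C@H](O[Si](C(C)C)(C(C)C)C(C)C)[C@@H]1C(C)=C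
F2 | step 10 | 7β-phenylselanyl 6-ketone, 1(10)E | O=C1C[C@@H](CO[Si](c2ccccc2)(c2ccccc2)C(C)(C)C)C[C@H](O[Si](C(C)C)(C(C)C)C(C)C)/C=C(\C)CC[C@H]1[Se]c1ccccc1
F3 | step 10 | 7E isomer of dienone 22 | O=C1C[C@@H](CO[Si](c2ccccc2)(c2ccccc2)C(C)(C)C)C[C@H](O[Si](C(C)C)(C(C)C)C(C)C)/C=C(\C)C/C=C/1
F4 | step 6 | 1α,2α-epoxy ketone from 10 | O=C1C[C@@H](CO[Si](c2ccccc2)(c2ccccc2)C(C)(C)C)C[C@@H]2O[C@]12C(C)=C
F5 | step 14 | 6α-(allyl malonyloxy)-7α,8α-epoxide | C=CCOC(=O)CC(=O)O[C@@H]1C[C@@H](CO[Si](c2ccccc2)(c2ccccc2)C(C)(C)C)C[C@H](O[Si](C(C)C)(C(C)C)C(C)C)/C=C(\C)C[C@@H]2O[C@@H]21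
F6 | step 14 | 11-(allyloxycarbonyl)-8α-hydroxy-6α,12-olide | C=CCOC(=O)C1C(=O)O[C@@H]2C[C@@H](CO[Si](c3ccccc3)(c3ccccc3)C(C)(C)C)C[C@H](O[Si](C(C)C)(C(C)C)C(C)C)/C=C(\C)C[C@H](O)[C@@H]12
F7 | step 14 | 11-carboxy-8α-hydroxy-6α,12-olide | OC(=O)C1C(=O)O[C@@H]2C[C@@H](CO[Si](c3ccccc3)(c3ccccc3)C(C)(C)C)C[C@H](O[Si](C(C)C)(C(C)C)C(C)C)/C=C(\C)C[C@H](O)[C@@H]12
F8 | step 17 | 1β,10α-epoxide of 30 | C=C1C(=O)O[C@@H]2C[C@@H](CO[Si](c3ccccc3)(c3ccccc3)C(C)(C)C)C[C@H](O[Si](C(C)C)(C(C)C)C(C)C)[C@H]3O[C@]3(C)C[C@H](OC(=O)/C(C)=C/C)[C@@H]12
A1 | alternative 1 | methyl (Z)-2-(bromomethyl)enoate aldehyde, open chain C6 to C7 with 2α, 8α and 15 silyl ethers | COC(=O)/C(CBr)=C/[C@@H](O[Si](C)(C)C(C)(C)C)C/C(C)=C/[C@@H](O[Si](C)(C)C(C)(C)C)C[C@H](CO[Si](C)(C)C(C)(C)C)CC=O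
A2 | alternative 1 | tris(tert-butyldimethylsilyl) methylene lactone, 1(10)E | C=C1C(=O)O[C@@H]2C[C@@H](CO[Si](C)(C)C(C)(C)C)C[C@H](O[Si](C)(C)C(C)(C)C)/C=C(\C)C[C@H](O[Si](C)(C)C(C)(C)C)[C@@H]12
A3 | alternative 2 | acyclic triene, metathesis precursor of 23 | C=C[C@@H](O)C[C@@H](CO[Si](c1ccccc1)(c1ccccc1)C(C)(C)C)C[C@H](O[Si](C(C)C)(C(C)C)C(C)C)/C=C(\C)CC=C
A4 | alternative 3 | thirteen-membered bis-allylic ether (O between C6 and C12) | C/C1=C\[C@@H](O[Si](C)(C)C(C)(C)C)C/C(C)=C/[C@@H](O[Si](C)(C)C(C)(C)C)C/C(CO[Si](C)(C)C(C)(C)C)=C/COC1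
A5 | alternative 3 | ring-contracted 6α-hydroxy-7β-isopropenyl-1(10),4-diene | O[C@@H]1/C=C(CO[Si](C)(C)C(C)(C)C)/C[C@H](O[Si](C)(C)C(C)(C)C)/C=C(\C)C[C@H](O[Si](C)(C)C(C)(C)C)[C@H]1C(C)=C
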